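(Readings and results were generated by integration for an exercise, and the scatter is random.)

Substrate will be left over in both flasks, because each holds 20 mM of it against 10.0 mM of coupling partner in west and 3.00 mM in south-east. If the two react one for one, as we assume, coupling partner is the limiting reagent and caps product at 50.0% in west and 15.0% in south-east.

the same everywhere: substrate 20 mM; free catalyst 0.50 mM; impurity 0.26 mM
- delta: coupling partner 4.1 mM; temperature 65 °C; run made earlier
- eta: coupling partner 13 mM; temperature 80 °C; run made earlier
- west: coupling partner 10.0 mM; temperature 80 °C; time 30 min
- south-east: coupling partner 3.00 mM; temperature 80 °C; time 60 min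

| run | time / min | product / % | substrate / % |
|---|---|---|---|
| delta | 2.00 | 2.4 | 98.3 |
| delta | 6.00 | 1.0 | 98.4 |
| delta | 10.0 | 2.5 | 99.4 |
| delta | 15.0 | 1.3 | 99.0 |
| delta | 25.0 | 6.0 | 94.9 |
| delta | 30.0 | 4.9 | 94.6 |
| eta | 1.00 | 2.9 | 100.3 |
| eta | 3.00 | 2.1 | 96.8 |
| eta | 5.00 | 5.0 | 95.8 |
| eta | 8.00 | 8.2 | 91.3 |
| eta | 12.0 | 12.2 | 89.7 |
| eta | 15.0 | 14.2 | 86.3 |

(readings scatter by 1 percentage point)

- what was read earlier has a scatter of 1 percentage point, one standard deviation

* the flask that ends with the higher amount of product, in percent of the substrate charged, or "neither" when 2 percentage points or less lies between them (west / south-east / neither)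
* final product, as a percentage of the substrate charged, in west
* final product, as a percentage of the substrate charged, in south-east

We leave delta aside, since it differs from both flasks in temperature and in coupling partner. Eta shares their temperature, free catalyst and impurity, and at 15.0 min it shows 14.2% product. We commit to a first-order fall of coupling partner, so c(coupling partner) is its charge times exp(−k t), and eta's last reading gives the partner decay constant k, the fraction of the remaining coupling partner used per minute, 0.0164 /min, a reading that carries the scatter of 1 percentage point. By our reckoning, west will show 19.5% and south-east 9.40%, so west ends above south-east's cap. Keep the bath at 80 °C and add nothing, for k was read from eta at that temperature, with that free catalyst and impurity.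

The forecast, “Taking the middle” of its bracket, says west, with 23% for west and 12% for south-east, each higher than our reckoning .

West ends at 21.7% and south-east at 11.9%, so west holds more product, and both stand above our reckoning .

coupling partner + free catalyst ⇌ catalyst intermediate A (K = 53.0 /M, k = 1600 /M/min, Ea = 43.0 kJ/mol, ΔH = −33.0 kJ/mol); catalyst intermediate A → catalyst intermediate B (k = 2.50 /min, Ea = 90.0 kJ/mol); catalyst intermediate C → free catalyst + product (k = 14.0 /min, Ea = 99.0 kJ/mol); substrate + catalyst intermediate B → catalyst intermediate C (k = 530 /M/min, Ea = 52.0 kJ/mol); free catalyst + impurity → spent catalyst (k = 37000 /M/min, Ea = 47.0 kJ/mol); (constants at 80 °C) South-east keeps 20% of its coupling partner unbound at 60.0 min, whereas our reckoning with k leaves 37.3%. For the neighbour of south-east charged with 5.1 mM of coupling partner, k gives 16.0% over the same time, and that flask stands at 19.6%.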